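I decide to count this flask in turnovers, meaning percent of target made per mol% of free catalyst charged, and to add the processes one at a time.

| setting | Monday's | Thursday's | ash | birch | elm | alder | maple |
|---|---|---|---|---|---|---|---|
| solid substrate | 0.89 M | 0.89 M | 0.89 M | 0.89 M | 0.89 M | 0.89 M | 0.89 M |
| free catalyst | 1.4 mol% | 8.1 mol% | 6 mol% | 1 mol% | 5 mol% | 3 mol% | 1.6 mol% |
| temperature | 85 °C | 96 °C | 90 °C | 90 °C | 90 °C | 90 °C | 90 °C |
| remark | run made earlier | run made earlier |  |  |  |  |  |
| time |  |  | 6.0 h | 6.0 h | 6.0 h | 6.0 h | 6.0 h |

| run | time / h | target / % | solid substrate / % |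
|---|---|---|---|
| Monday's | 0.250 | 0.5 | 87.9 |
| Monday's | 0.333 | 0.3 | 87.0 |
| Monday's | 0.500 | 0.4 | 83.2 |
| Monday's | 0.833 | 0 | 74.3 |
| Monday's | 1.33 | 3.6 | 66.7 |
| Monday's | 2.00 | 2.8 | 57.5 |
| Monday's | 3.00 | 3.9 | 54.9 |
| Thursday's | 0.167 | 0.8 | 92.4 |
| Thursday's | 0.500 | 3.5 | 81.1 |
| Thursday's | 0.833 | 9.0 | 71.0 |
| Thursday's | 1.33 | 16.2 | 60.0 |
| Thursday's | 2.00 | 25.5 | 45.4 |
| Thursday's | 2.50 | 31.1 | 38.8 |
| Thursday's | 3.00 | 36.5 | 33.1 |

(scatter of a reading: 1 percentage point)
- solid substrate is a solid; its amount is given per volume of the solution
- the numbers in the tables scatter with a standard deviation of 1 percentage point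
- at the start none of the solid substrate is in solution
- what has only dissolved of solid substrate counts as not reacted
- all flasks from highest to lowest amount of target, in percent of the solid substrate charged, at 6.0 h (ash / birch / elm / alder / maple)
- the amount of target, in percent of the solid substrate charged of the flask you put first, at 6.0 h
- the amount of target, in percent of the solid substrate charged of the flask you put last, at 6.0 h

First I take the main step by itself. Between 0.500 h and 2.00 h, Thursday's run gains turnovers at a rate of 1.81 /h, and held steady for 6.0 h that gives 10.9 turnovers.

Next I add the dissolving of the solid substrate. At 0.500 h the solid substrate reads 81.1% on Thursday and 83.2% on Monday, so its loss differs little between these two runs. Thursday's early loss of 0.378 /h of the charge is faster than the 0.109 /h that ash at 6 mol% would draw, so in my reckoning this addition leaves the count where it stands.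

Then I add fading. From 2.00 h to 3.00 h, Thursday's run slows to a turnover rate of 1.36 /h, below the earlier rate, and the two rates lie 1.25 h apart, which reads as a half-life of 3.01 h for the turnover rate of Thursday's run. This is a reading from scattered numbers of the rate as a whole, not a half-life of the catalyst. The 4.51 turnovers read at 3.00 h, plus the fading tail up to 6.0 h, give 7.45 turnovers per catalyst, the turnover number that I carry. I leave it uncorrected for the step from 96 °C to 90 °C, which is a risk. Target then follows the loading: my reckoning gives 44.7% in ash and 7.45% in birch.

The forecast gives ash > elm > alder > maple > birch, with 42% for the first and 5% for the last, on the ground that “the intermediate → target step is the catalyst-sensitive one”. Its figure for birch is lower than mine.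

The flasks give ash > elm > alder > maple > birch, with 49.9% in ash and 9.71% in birch, which is 8.32 and 9.71 turnovers against my 7.45.

    starting material + free catalyst → catalyst intermediate A (k = 0.173 /M/min, Ea = 61.0 kJ/mol)
    catalyst intermediate A → catalyst intermediate B (k = 0.727 /min, Ea = 88.0 kJ/mol)
    catalyst intermediate B → free catalyst + target (k = 55.4 /min, Ea = 90.0 kJ/mol)
    solid substrate ⇌ starting material, rate k4*(cs4 - [starting material]) while solid is left; crystals form when [starting material] > cs4 (solubility = 0.390 M, k = 0.0186 /min)
    free catalyst → spent catalyst (k = 0.00366 /min, Ea = 115 kJ/mol)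
    (constants at 90 °C)

At 90 °C, free catalyst turns into spent catalyst with a half-life of 3.16 h, shorter than the 6.0 h of the flask. At 6.00 h, 26.9% of the catalyst charged is still free in ash and 26.9% in birch. The neighbour of birch with 4 mol% of free catalyst makes 35.3% of target, which is 8.82 turnovers.

(The numbers in the tables were generated by integration with made-up constants.)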